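**Strategy.** The plan cuts the C4–C5 bond of the ring, numbered C1 (secondary carbinol), C2=C3, C4, C5 (tertiary carbinol) and C6. With chain carbon C1' at the carboxyl level, C1'–C5–C4–C3=C2 is the γ,δ-unsaturated acid pattern left by a [3,3] shift. An Ireland–Claisen rearrangement of a six-membered vinyl lactone therefore does four things in one operation. It closes the cyclohexene, sets the cis C2=C3 alkene, builds the oxygenated quaternary C5 by chirality transfer, and releases C1' as CO2H. The precursor is a tartrate-derived 5,6-cis 5-silyloxy-3-hydroxy-6-vinyl-δ-valerolactone, silylated in the flask. The C15 chain is added last by opening a C5 spiro-epoxide.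

Key step: step 8

Remark on the chemistry: the α-hydroxylation in step 7 may give both epimers at the lactone α-carbon. The expected one is drawn, and either serves because that carbon becomes planar in step 8.

Step 1
Reactants: 1 dimethyl (4R,5R)-2,2-dimethyl-1,3-dioxolane-4,5-dicarboxylate (dimethyl 2,3-O-isopropylidene-L-tartrate)
Product: 3 (4S,5S)-2,2-dimethyl-4,5-divinyl-1,3-dioxolane, via dialdehyde 2 (not isolated)
Conditions: i-Bu2AlH (2.1 equiv), toluene, −78 °C; then Ph3P=CH2 [Ph3PCH3Br, NaN(SiMe3)2, THF], −78 °C → rt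
Reagents that add atoms: methyltriphenylphosphonium bromide, C[P+](c1ccccc1)(c1ccccc1)c1ccccc1.[Br-]
Why: Low-temperature half-reduction of both esters stops at the aluminium hemiacetal and the aldehyde groups freed on warming are captured at once by Wittig methylenation, so the epimerisable dialdehyde is never handled and both tartrate stereocentres carry over unchanged (R becomes S only through the change in substituent ranking).

Step 2
Reactants: 3 (4S,5S)-2,2-dimethyl-4,5-divinyl-1,3-dioxolane
Product: 4 (3S,4S)-hexa-1,5-diene-3,4-diol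
Conditions: p-TsOH·H2O (cat.), MeOH–H2O, 50 °C
Reagents that add atoms: none
Why: Acid-catalysed acetal hydrolysis breaks only the acetal C–O bonds, so both carbinol centres keep their configuration, and dilute acid does not ionise an allylic alcohol whose cation would be destabilised by the neighbouring oxygen.

Step 3
Reactants: 4 (3S,4S)-hexa-1,5-diene-3,4-diol
Product: 5 (3S,4S)-4-(tert-butyldimethylsilyloxy)hexa-1,5-dien-3-ol
Conditions: NaH (1.0 equiv), THF, 0 °C → rt; t-BuMe2SiCl (1.0 equiv)
Reagents that add atoms: tert-butyldimethylsilyl chloride, CC(C)(C)[Si](C)(C)Cl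
Why: Monosilylation of a symmetrical diol through its poorly soluble monosodium alkoxide; the C2 axis makes the two hydroxyls equivalent, so only one mono-ether can form and a later 1,2-silyl shift would be degenerate.

Step 4
Reactants: 5 (3S,4S)-4-(tert-butyldimethylsilyloxy)hexa-1,5-dien-3-ol; 6 acryloyl chloride
Product: 7 (3S,4S)-4-(tert-butyldimethylsilyloxy)hexa-1,5-dien-3-yl acrylate
Conditions: Et3N (2 equiv), CH2Cl2, −20 → 0 °C
Reagents that add atoms: none
Why: Plain O-acylation of a secondary alcohol by an acid chloride with an amine base, run cold to suppress acrylate polymerisation; no stereocentre is touched.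

Step 5
Reactants: 7 (3S,4S)-4-(tert-butyldimethylsilyloxy)hexa-1,5-dien-3-yl acrylate
Product: 8 (5S,6S)-5-(tert-butyldimethylsilyloxy)-6-vinyl-5,6-dihydro-2H-pyran-2-one
Conditions: second-generation Grubbs catalyst RuCl2(=CHPh)(PCy3)(H2IMes) (5 mol %), CH2Cl2 (0.01 M), reflux
Reagents that add atoms: none
Why: Ring-closing metathesis in which the ruthenium carbene loads on an electron-rich vinyl group and closes onto the acrylate; closure through the vinyl next to the silyl ether to the six-membered enoate is the known preference over butenolide formation for protected dienediol acrylates, and the threo diol translates into the 5,6-cis lactone.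

Step 6
Reactants: 8 (5S,6S)-5-(tert-butyldimethylsilyloxy)-6-vinyl-5,6-dihydro-2H-pyran-2-one
Product: 9 (5S,6S)-5-(tert-butyldimethylsilyloxy)-6-vinyltetrahydro-2H-pyran-2-one
Conditions: Cu(OAc)2·H2O (5 mol %), 1,2-(Ph2P)2C6H4 (5 mol %), (EtO)2MeSiH (1.2 equiv), t-BuOH (1.2 equiv), toluene, 0 °C → rt
Reagents that add atoms: none
Why: Copper hydride conjugate reduction, established for α,β-unsaturated lactones, delivers hydride only to the polarised C3=C4 bond and t-BuOH protonates the copper enolate, so the isolated vinyl group, the allylic C–O bond and the silyl ether stay intact.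

Step 7
Reactants: 9 (5S,6S)-5-(tert-butyldimethylsilyloxy)-6-vinyltetrahydro-2H-pyran-2-one
Product: 10 (3S,5S,6S)-5-(tert-butyldimethylsilyloxy)-3-hydroxy-6-vinyltetrahydro-2H-pyran-2-one
Conditions: NaN(SiMe3)2 (1.2 equiv), THF, −78 °C; 2-(phenylsulfonyl)-3-phenyloxaziridine (1.4 equiv), −78 °C; aq. NH4Cl
Reagents that add atoms: 2-(phenylsulfonyl)-3-phenyloxaziridine, O=S(=O)(c1ccccc1)N1OC1c1ccccc1
Why: Davis oxidation of the sodium lactone enolate, in which the oxaziridine should approach anti to the vinyl and silyloxy groups to give mainly the (3S) alcohol; this centre is erased in step 8, and at −78 °C the allyl ester enolate does not rearrange.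

Step 8
Reactants: 10 (3S,5S,6S)-5-(tert-butyldimethylsilyloxy)-3-hydroxy-6-vinyltetrahydro-2H-pyran-2-one
Product: 14 (1S,5S)-5-(tert-butyldimethylsilyloxy)-1-hydroxycyclohex-3-ene-1-carboxylic acid, via O-trimethylsilyl lactone 11 (not isolated), via cyclic silyl ketene acetal 12 (not isolated), via bis-silylated acid 13 (not isolated)
Conditions: Me3SiCl–Et3N (1:1, 6 equiv), THF, −78 °C; LiN(SiMe3)2 (3 equiv), −78 → 0 °C; toluene, 105 °C; then 0.5 M aq. HCl, THF, 0 °C → rt
Reagents that add atoms: chlorotrimethylsilane, C[Si](C)(C)Cl (carried only by 11–13, removed again in the work-up)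
Why: Excess base and Me3SiCl first cap the 3-hydroxyl (11) and then trap the lactone enolate on oxygen as the planar cyclic ketene acetal 12, which on heating undergoes a concerted suprafacial [3,3] shift: the vinyl terminus (future C4) bonds to the ketene acetal carbon (future C5), the allylic C2–O bond breaks and the π bond settles at C2=C3, leaving the former carbonyl as the silyl carboxylate C1'. The closest known reaction type is the Ireland–Claisen rearrangement of ω-vinyl lactone silyl ketene acetals to cycloalkenecarboxylic acids, together with the same rearrangement of α-oxygenated (glycolate, lactate) allyl esters and of 6-alkenyl-1,4-dioxan-2-ones, so only the combination is specific to this molecule. The cyclohexene closes by pericyclic ring contraction through a boat-like, bicyclo[2.2.2]octane-shaped transition state imposed by the two-carbon tether C6–C1, and the new alkene is cis because it is endocyclic. The one new stereocentre, C5, is fixed by chirality transfer from the C2–O stereocentre that is destroyed: the vinyl group can reach only the face of the ketene acetal on which it stands, and since the C1 silyloxy group is cis to it in the lactone, C1–O and C5–O come out cis with C1' trans to both, whichever C3 epimer of 10 is used. The step needs O- rather than C-silylation and rearrangement rather than elimination, which are secured by the in situ Me3SiCl–Et3N quench at a fully substituted α-carbon, by the absence of a β-leaving group, and by the 5,6-cis arrangement that lets the vinyl group turn axial while the bulky silyl ether stays equatorial. Brief dilute acid then strips both Me3Si groups but not the t-BuMe2Si ether, and 14 can be purified by acid–base extraction.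

Step 9
Reactants: 14 (1S,5S)-5-(tert-butyldimethylsilyloxy)-1-hydroxycyclohex-3-ene-1-carboxylic acid
Product: 15 (1S,5S)-5-(tert-butyldimethylsilyloxy)-1-(hydroxymethyl)cyclohex-3-en-1-ol
Conditions: LiAlH4 (3 equiv), THF, 0 °C → rt; aq. work-up
Reagents that add atoms: none
Why: Hydride reduction of a carboxylic acid to the primary alcohol turns C1' into CH2OH, while the isolated alkene, the silyl ether (kept safe by avoiding prolonged heating) and both stereocentres are untouched.

Step 10
Reactants: 15 (1S,5S)-5-(tert-butyldimethylsilyloxy)-1-(hydroxymethyl)cyclohex-3-en-1-ol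
Product: 17 (3S,7S)-7-(tert-butyldimethylsilyloxy)-1-oxaspiro[2.5]oct-5-ene, via primary tosylate 16 (not isolated)
Conditions: TsCl (1.1 equiv), Et3N (2 equiv), 4-(dimethylamino)pyridine (cat.), CH2Cl2, 0 °C → rt; then K2CO3, MeOH, rt
Reagents that add atoms: p-toluenesulfonyl chloride, Cc1ccc(cc1)S(=O)(=O)Cl (carried only by 16)
Why: Selective sulfonylation of the primary over the tertiary hydroxyl followed by intramolecular Williamson (3-exo-tet) closure; the C5–O bond is never broken, so C5 keeps its configuration, and the mild carbonate base avoids silyl migration.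

Step 11
Reactants: 18 (4-bromobutyl)benzene
Product: 19 (4-phenylbutyl)triphenylphosphonium bromide
Conditions: PPh3, MeCN, reflux
Reagents that add atoms: triphenylphosphine, c1ccc(cc1)P(c1ccccc1)c1ccccc1
Why: SN2 quaternisation of triphenylphosphine by an unhindered primary bromide, the standard entry to a Wittig salt.

Step 12
Reactants: 20 11-bromoundecan-1-ol
Product: 21 11-bromoundecanal
Conditions: 2,2,6,6-tetramethylpiperidine-1-oxyl (TEMPO, 10 mol %), PhI(OAc)2 (1.1 equiv), CH2Cl2, rt
Reagents that add atoms: none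
Why: Oxoammonium-mediated oxidation of a primary alcohol stops at the aldehyde under anhydrous conditions and leaves the primary bromide alone.

Step 13
Reactants: 19 (4-phenylbutyl)triphenylphosphonium bromide; 21 11-bromoundecanal
Product: 23 [(4Z)-15-bromopentadec-4-en-1-yl]benzene, via phosphorus ylide 22 (not isolated)
Conditions: NaN(SiMe3)2 (1.0 equiv), THF, 0 °C; then 21 (1.05 equiv), −78 °C → rt
Reagents that add atoms: none
Why: Wittig olefination with a non-stabilised ylide under lithium-free conditions proceeds through the kinetically favoured cis-oxaphosphetane and should be highly Z-selective, and carbonyl addition at −78 °C is far faster than alkylation of the ylide by the primary bromide.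

Step 14
Reactants: 17 (3S,7S)-7-(tert-butyldimethylsilyloxy)-1-oxaspiro[2.5]oct-5-ene; 23 [(4Z)-15-bromopentadec-4-en-1-yl]benzene
Product: 25 (1S,5S)-5-(tert-butyldimethylsilyloxy)-1-[(12Z)-16-phenylhexadec-12-en-1-yl]cyclohex-3-en-1-ol, via Grignard reagent 24 (not isolated)
Conditions: 23 (2 equiv), Mg, THF, 40 °C; CuI (10 mol %), −30 °C; 17, −30 → 0 °C; aq. NH4Cl
Reagents that add atoms: magnesium, [Mg] (carried only by 24)
Why: Copper-catalysed SN2 opening of a 2,2-disubstituted epoxide by a primary alkyl Grignard reagent takes place at the unsubstituted CH2 (C1'), forming C1'–C2' without touching the C5–O bond, while the isolated Z-alkene and the allylic silyl ether are inert.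

Step 15
Reactants: 25 (1S,5S)-5-(tert-butyldimethylsilyloxy)-1-[(12Z)-16-phenylhexadec-12-en-1-yl]cyclohex-3-en-1-ol
Product: 26 (1S,3S)-1-[(12Z)-16-phenylhexadec-12-en-1-yl]cyclohex-4-ene-1,3-diol (target)
Conditions: Bu4NF (1.5 equiv), THF, rt
Reagents that add atoms: none
Why: Fluoride-induced cleavage of the Si–O bond frees the C1 hydroxyl with retention, since the C1–O bond is not involved, and nothing else in the molecule responds to fluoride.

**Compound list**

1 | dimethyl (4R,5R)-2,2-dimethyl-1,3-dioxolane-4,5-dicarboxylate | COC(=O)[C@@H]1OC(C)(C)O[C@H]1C(=O)OC | starting material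
2 | (4R,5R)-2,2-dimethyl-1,3-dioxolane-4,5-dicarbaldehyde | O=C[C@@H]1OC(C)(C)O[C@H]1C=O | intermediate
3 | (4S,5S)-2,2-dimethyl-4,5-divinyl-1,3-dioxolane | C=C[C@@H]1OC(C)(C)O[C@H]1C=C | intermediate
4 | (3S,4S)-hexa-1,5-diene-3,4-diol | C=C[C@H](O)[C@@H](O)C=C | intermediate
5 | (3S,4S)-4-(tert-butyldimethylsilyloxy)hexa-1,5-dien-3-ol | C=C[C@H](O)[C@@H](O[Si](C)(C)C(C)(C)C)C=C | intermediate
6 | acryloyl chloride | C=CC(Cl)=O | starting material
7 | (3S,4S)-4-(tert-butyldimethylsilyloxy)hexa-1,5-dien-3-yl acrylate | C=CC(=O)O[C@@H](C=C)[C@@H](O[Si](C)(C)C(C)(C)C)C=C | intermediate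
8 | (5S,6S)-5-(tert-butyldimethylsilyloxy)-6-vinyl-5,6-dihydro-2H-pyran-2-one | O=C1O[C@@H](C=C)[C@@H](O[Si](C)(C)C(C)(C)C)C=C1 | intermediate
9 | (5S,6S)-5-(tert-butyldimethylsilyloxy)-6-vinyltetrahydro-2H-pyran-2-one | O=C1O[C@@H](C=C)[C@@H](O[Si](C)(C)C(C)(C)C)CC1 | intermediate
10 | (3S,5S,6S)-5-(tert-butyldimethylsilyloxy)-3-hydroxy-6-vinyltetrahydro-2H-pyran-2-one (3-epimer equally usable) | O=C1O[C@@H](C=C)[C@@H](O[Si](C)(C)C(C)(C)C)C[C@@H]1O | intermediate
11 | (3S,5S,6S)-5-(tert-butyldimethylsilyloxy)-3-(trimethylsilyloxy)-6-vinyltetrahydro-2H-pyran-2-one | O=C1O[C@@H](C=C)[C@@H](O[Si](C)(C)C(C)(C)C)C[C@@H]1O[Si](C)(C)C | intermediate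
12 | (2S,3S)-3-(tert-butyldimethylsilyloxy)-5,6-bis(trimethylsilyloxy)-2-vinyl-3,4-dihydro-2H-pyran | C[Si](C)(C)OC1=C(O[Si](C)(C)C)C[C@H](O[Si](C)(C)C(C)(C)C)[C@H](C=C)O1 | intermediate
13 | trimethylsilyl (1S,5S)-5-(tert-butyldimethylsilyloxy)-1-(trimethylsilyloxy)cyclohex-3-ene-1-carboxylate | CC(C)(C)[Si](C)(C)O[C@@H]1C=CC[C@@](O[Si](C)(C)C)(C(=O)O[Si](C)(C)C)C1 | intermediate
14 | (1S,5S)-5-(tert-butyldimethylsilyloxy)-1-hydroxycyclohex-3-ene-1-carboxylic acid | CC(C)(C)[Si](C)(C)O[C@@H]1C=CC[C@@](O)(C(=O)O)C1 | intermediate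
15 | (1S,5S)-5-(tert-butyldimethylsilyloxy)-1-(hydroxymethyl)cyclohex-3-en-1-ol | CC(C)(C)[Si](C)(C)O[C@@H]1C=CC[C@@](O)(CO)C1 | intermediate
16 | [(1S,5S)-5-(tert-butyldimethylsilyloxy)-1-hydroxycyclohex-3-en-1-yl]methyl p-toluenesulfonate | CC(C)(C)[Si](C)(C)O[C@@H]1C=CC[C@@](O)(COS(=O)(=O)c2ccc(C)cc2)C1 | intermediate
17 | (3S,7S)-7-(tert-butyldimethylsilyloxy)-1-oxaspiro[2.5]oct-5-ene | CC(C)(C)[Si](C)(C)O[C@@H]1C=CC[C@@]2(CO2)C1 | intermediate
18 | (4-bromobutyl)benzene | BrCCCCc1ccccc1 | starting material
19 | (4-phenylbutyl)triphenylphosphonium bromide | [Br-].c1ccccc1CCCC[P+](c1ccccc1)(c1ccccc1)c1ccccc1 | intermediate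
20 | 11-bromoundecan-1-ol | OCCCCCCCCCCCBr | starting material
21 | 11-bromoundecanal | O=CCCCCCCCCCCBr | intermediate
22 | (4-phenylbutylidene)triphenylphosphorane | c1ccccc1CCCC=P(c1ccccc1)(c1ccccc1)c1ccccc1 | intermediate
23 | [(4Z)-15-bromopentadec-4-en-1-yl]benzene | BrCCCCCCCCCC/C=C\CCCc1ccccc1 | intermediate
24 | [(11Z)-15-phenylpentadec-11-en-1-yl]magnesium bromide | Br[Mg]CCCCCCCCCC/C=C\CCCc1ccccc1 | intermediate
25 | (1S,5S)-5-(tert-butyldimethylsilyloxy)-1-[(12Z)-16-phenylhexadec-12-en-1-yl]cyclohex-3-en-1-ol | CC(C)(C)[Si](C)(C)O[C@@H]1C=CC[C@@](O)(CCCCCCCCCCC/C=C\CCCc2ccccc2)C1 | intermediate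
26 | (1S,3S)-1-[(12Z)-16-phenylhexadec-12-en-1-yl]cyclohex-4-ene-1,3-diol | O[C@@H]1C=CC[C@@](O)(CCCCCCCCCCC/C=C\CCCc2ccccc2)C1 | target

**Step count.** Total: 15 steps. Longest linear sequence: 12 steps (steps 1–10, 14 and 15).

**Steps most likely to fail**

1. Step 8.
- What may go wrong: incomplete enolisation of the α-silyloxy lactone, silylation on carbon instead of oxygen, or thermal breakdown of the crowded ketene acetal by loss of the allylic carboxylate before the strained boat-like transition state is reached.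
- Fallback: move the oxygenation behind the ring contraction. It sets out from 9.
- LiN(SiMe3)2 and Me3SiCl–Et3N in THF at −78 °C give (2S,3S)-3-(tert-butyldimethylsilyloxy)-6-(trimethylsilyloxy)-2-vinyl-3,4-dihydro-2H-pyran F1.
- In refluxing toluene F1 rearranges, in the plain and best-known form of this reaction, to trimethylsilyl (1R,5S)-5-(tert-butyldimethylsilyloxy)cyclohex-3-ene-1-carboxylate F2.
- Aqueous work-up gives (1R,5S)-5-(tert-butyldimethylsilyloxy)cyclohex-3-ene-1-carboxylic acid F3.
- MeI and K2CO3 in DMF give methyl (1R,5S)-5-(tert-butyldimethylsilyloxy)cyclohex-3-ene-1-carboxylate F4.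
- Davis oxidation of its enolate (KN(SiMe3)2, 2-(phenylsulfonyl)-3-phenyloxaziridine, THF, −78 °C) gives methyl (1S,5S)-5-(tert-butyldimethylsilyloxy)-1-hydroxycyclohex-3-ene-1-carboxylate F5.
- The oxidant is expected to approach the exocyclic enolate from the equatorial direction, cis to the pseudo-equatorial silyloxy group, and the epimers should be separable.
- LiAlH4 reduction of F5 comes back to the route at 15.

2. Step 5.
- What may go wrong: closure through the wrong vinyl group to the five-membered butenolide, or oligomerisation by cross-metathesis of the remaining vinyl group.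
- Fallback: let a lactonisation, not a competition between two ring closures, fix the ring size. It sets out from 4.
- NaH and Et3SiCl give (3S,4S)-4-(triethylsilyloxy)hexa-1,5-dien-3-ol F6.
- Cross-metathesis with methyl acrylate uses the second-generation Hoveyda–Grubbs catalyst RuCl2(=CH-2-(i-PrO)C6H4)(H2IMes). It should take place at the less hindered vinyl next to the free hydroxyl and give methyl (2E,4S,5S)-4-hydroxy-5-(triethylsilyloxy)hepta-2,6-dienoate F7.
- t-BuMe2SiOTf and 2,6-lutidine give methyl (2E,4S,5S)-4-(tert-butyldimethylsilyloxy)-5-(triethylsilyloxy)hepta-2,6-dienoate F8.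
- The copper hydride conditions of step 6 give methyl (4S,5S)-4-(tert-butyldimethylsilyloxy)-5-(triethylsilyloxy)hept-6-enoate F9.
- Pyridinium p-toluenesulfonate in MeOH removes only the triethylsilyl group, and methyl (4S,5S)-4-(tert-butyldimethylsilyloxy)-5-hydroxyhept-6-enoate F10 lactonises in the flask.
- This comes back to the route at 9.

3. Step 14.
- What may go wrong: opening of the epoxide by magnesium halide to the bromohydrin, Lewis-acid-induced rearrangement of the epoxide to the aldehyde, or homocoupling of the Grignard reagent.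
- Fallback: replace the organometallic by a sulfone-stabilised carbanion. It sets out from 23 and uses 17.
- PhSO2Na in DMF gives [(4Z)-15-(phenylsulfonyl)pentadec-4-en-1-yl]benzene F11.
- n-BuLi in THF at −78 °C gives the α-lithio sulfone F12.
- F12 opens 17 at C1' to (1S,5S)-5-(tert-butyldimethylsilyloxy)-1-[(12Z)-16-phenyl-2-(phenylsulfonyl)hexadec-12-en-1-yl]cyclohex-3-en-1-ol F13, epimeric at the sulfone carbon, which does not matter.
- Reductive desulfonylation with Na(Hg) and Na2HPO4 in MeOH leaves isolated alkenes alone and cannot eliminate, because the hydroxyl is γ to the sulfone. It comes back to the route at 25.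

**Further compounds**

F1 | step 8 | (2S,3S)-3-(tert-butyldimethylsilyloxy)-6-(trimethylsilyloxy)-2-vinyl-3,4-dihydro-2H-pyran | C[Si](C)(C)OC1=CC[C@H](O[Si](C)(C)C(C)(C)C)[C@H](C=C)O1
F2 | step 8 | trimethylsilyl (1R,5S)-5-(tert-butyldimethylsilyloxy)cyclohex-3-ene-1-carboxylate | CC(C)(C)[Si](C)(C)O[C@@H]1C=CC[C@@H](C(=O)O[Si](C)(C)C)C1
F3 | step 8 | (1R,5S)-5-(tert-butyldimethylsilyloxy)cyclohex-3-ene-1-carboxylic acid | CC(C)(C)[Si](C)(C)O[C@@H]1C=CC[C@@H](C(=O)O)C1
F4 | step 8 | methyl (1R,5S)-5-(tert-butyldimethylsilyloxy)cyclohex-3-ene-1-carboxylate | CC(C)(C)[Si](C)(C)O[C@@H]1C=CC[C@@H](C(=O)OC)C1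
F5 | step 8 | methyl (1S,5S)-5-(tert-butyldimethylsilyloxy)-1-hydroxycyclohex-3-ene-1-carboxylate | CC(C)(C)[Si](C)(C)O[C@@H]1C=CC[C@@](O)(C(=O)OC)C1
F6 | step 5 | (3S,4S)-4-(triethylsilyloxy)hexa-1,5-dien-3-ol | C=C[C@H](O)[C@@H](O[Si](CC)(CC)CC)C=C
F7 | step 5 | methyl (2E,4S,5S)-4-hydroxy-5-(triethylsilyloxy)hepta-2,6-dienoate | COC(=O)/C=C/[C@H](O)[C@@H](O[Si](CC)(CC)CC)C=C
F8 | step 5 | methyl (2E,4S,5S)-4-(tert-butyldimethylsilyloxy)-5-(triethylsilyloxy)hepta-2,6-dienoate | COC(=O)/C=C/[C@H](O[Si](C)(C)C(C)(C)C)[C@@H](O[Si](CC)(CC)CC)C=C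
F9 | step 5 | methyl (4S,5S)-4-(tert-butyldimethylsilyloxy)-5-(triethylsilyloxy)hept-6-enoate | COC(=O)CC[C@H](O[Si](C)(C)C(C)(C)C)[C@@H](O[Si](CC)(CC)CC)C=C
F10 | step 5 | methyl (4S,5S)-4-(tert-butyldimethylsilyloxy)-5-hydroxyhept-6-enoate | COC(=O)CC[C@H](O[Si](C)(C)C(C)(C)C)[C@@H](O)C=C
F11 | step 14 | [(4Z)-15-(phenylsulfonyl)pentadec-4-en-1-yl]benzene | O=S(=O)(CCCCCCCCCC/C=C\CCCc1ccccc1)c1ccccc1
F12 | step 14 | [(11Z)-15-phenyl-1-(phenylsulfonyl)pentadec-11-en-1-yl]lithium | [Li]C(CCCCCCCCC/C=C\CCCc1ccccc1)S(=O)(=O)c1ccccc1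
F13 | step 14 | (1S,5S)-5-(tert-butyldimethylsilyloxy)-1-[(12Z)-16-phenyl-2-(phenylsulfonyl)hexadec-12-en-1-yl]cyclohex-3-en-1-ol | CC(C)(C)[Si](C)(C)O[C@@H]1C=CC[C@@](O)(CC(CCCCCCCCC/C=C\CCCc2ccccc2)S(=O)(=O)c2ccccc2)C1
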